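**Strategy.** The dihydrofuran ring (O1–C2–C3–C3a–C7a) is disconnected at C3a–C3 and O1–C2, so that C3, C2, C1′, its methyl and its CH2O carbon all derive from one 2-substituted butadiene and the arene from an ortho-iodophenol. A palladium-catalysed heteroannulation makes both bonds, closes the dihydrofuran ring and sets C2 under ligand control in one operation. It exploits the branched C1′ unit on C2, which is the second alkene of the diene in disguise. The precursors are methyl 4-hydroxy-3-iodobenzoate and the TBS ether of 2-methylidenebut-3-en-1-ol. The surviving 1,1-disubstituted allylic alkene is then hydrogenated under catalyst control to set C1′, and the acrylate and coumarate arms are added last.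

Key step: step 3

Assumption: the ligand antipode written in step 5 is that expected to give 1′S; it is to be confirmed in a pilot run, and the mirror-image ligand is used otherwise with no other change. In step 3, a pilot run settles the choice of ligand antipode for 2S.

Design remarks: C5 stays a methyl ester through steps 3–5, so that no second alkene or aldehyde competes in the annulation or the hydrogenation. The allylic oxygen is carried as a silyl ether, which zerovalent palladium cannot ionise. Compound 1 is used as the racemate because its stereocentre is lost in step 1.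

Step 1
Reactants: 1 2-ethenyl-2-methyloxirane (racemic)
Product: 2 2-methylidenebut-3-en-1-ol
Conditions: LiN(iPr)2 (LDA, commercial solution, 1.3 equiv), Et2O, 0 °C → rt; then H2O
Reagents that add atoms: none
Why: The hindered amide removes a methyl proton and opens the epoxide by β-elimination (base-mediated epoxide-to-allylic-alcohol isomerisation), favoured here because the new alkene is conjugated with the vinyl group; no stereocentre is formed.

Step 2
Reactants: 2 2-methylidenebut-3-en-1-ol
Product: 3 tert-butyl(dimethyl)[(2-methylidenebut-3-en-1-yl)oxy]silane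
Conditions: TBSCl (1.1 equiv), imidazole (1.5 equiv), CH2Cl2, 0 °C → rt
Reagents that add atoms: tert-butyldimethylsilyl chloride, CC(C)(C)[Si](C)(C)Cl
Why: Standard imidazole-promoted silylation of a primary alcohol, which leaves the diene untouched and involves no stereocentre.

Step 3
Reactants: 4 methyl 4-hydroxy-3-iodobenzoate; 3 tert-butyl(dimethyl)[(2-methylidenebut-3-en-1-yl)oxy]silane
Product: 5 methyl (2S)-2-{3-[tert-butyl(dimethyl)silyl]oxyprop-1-en-2-yl}-2,3-dihydro-1-benzofuran-5-carboxylate
Conditions: Pd(OAc)2 (5 mol %), BINOL N,N-bis(1-phenylethyl)phosphoramidite (12 mol %, enantiomer giving the 2S product; diastereomer with both benzylic centres opposite in descriptor to the axis), K3PO4 (2 equiv), 3 (2 equiv), 1,4-dioxane, 70 °C; stopped at full conversion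
Reagents that add atoms: none
Why: Zerovalent palladium, formed in situ from Pd(OAc)2 and the phosphoramidite, inserts into the C–I bond of 4, and the divalent arylpalladium phenoxide adds syn across the CH=CH2 alkene of 3 with the aryl group going to the terminal CH2, which forms C3a–C3 and a π-allyl complex spanning C2, C1′ and the exocyclic CH2. The phenoxide then attacks the allyl terminus C2 to form O1–C2 and return zerovalent palladium; this is the Larock heteroannulation of ortho-iodophenols with 1,3-dienes, a known reaction type with enantioselective variants that use chiral monodentate phosphorus ligands. The dihydrofuran ring closes in a 5-exo mode, the alternative attack at the distal CH2 being a disfavoured 7-endo closure. C2 is the only new stereocentre and should be set by the chiral phosphoramidite on palladium, which differentiates the two faces of the allyl terminus, the diastereomeric π-allyl complexes being able to interconvert by η3–η1–η3 slippage through the unsubstituted CH2 end. The step needs insertion into the monosubstituted alkene and not the 1,1-disubstituted one, which the bulk of the CH2OTBS-bearing carbon secures, and ring closure to the five-membered ring, which ring size secures. The ester and silyl ether are expected to survive because the base is mild and a silyl ether is not an allylic leaving group.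

Step 4
Reactants: 5 methyl (2S)-2-{3-[tert-butyl(dimethyl)silyl]oxyprop-1-en-2-yl}-2,3-dihydro-1-benzofuran-5-carboxylate
Product: 6 methyl (2S)-2-(3-hydroxyprop-1-en-2-yl)-2,3-dihydro-1-benzofuran-5-carboxylate
Conditions: Bu4NF (1.2 equiv), THF, 0 °C; then H2O
Reagents that add atoms: none
Why: Fluoride-induced cleavage of a primary silyl ether, driven by Si–F bond formation, to which the methyl ester and the allylic aryl ether are inert at 0 °C, so C2 is untouched.

Step 5
Reactants: 6 methyl (2S)-2-(3-hydroxyprop-1-en-2-yl)-2,3-dihydro-1-benzofuran-5-carboxylate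
Product: 7 methyl (2S)-2-[(2S)-1-hydroxypropan-2-yl]-2,3-dihydro-1-benzofuran-5-carboxylate
Conditions: Ru(OAc)2[(R)-BINAP] (1 mol %), H2 (100 atm), MeOH, 25 °C
Reagents that add atoms: none
Why: Hydroxyl-directed asymmetric hydrogenation of an allylic alcohol with a divalent ruthenium BINAP diacetate complex (Noyori-type), in which the substrate binds through its oxygen and the BINAP chirality selects the alkene face that receives hydrogen, so that C1′ should be set as S under catalyst control, while high hydrogen pressure suppresses alkene migration and the ester and arene are not reduced.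

Step 6
Reactants: 7 methyl (2S)-2-[(2S)-1-hydroxypropan-2-yl]-2,3-dihydro-1-benzofuran-5-carboxylate
Product: 8 (2S)-2-[(2S)-5-(hydroxymethyl)-2,3-dihydro-1-benzofuran-2-yl]propan-1-ol
Conditions: LiAlH4 (1.5 equiv), THF, 0 °C; then H2O
Reagents that add atoms: none
Why: Hydride reduction of a benzoate ester to the benzylic alcohol, in a molecule with no other reducible group and with both stereocentres remote from any acidic site.

Step 7
Reactants: 8 (2S)-2-[(2S)-5-(hydroxymethyl)-2,3-dihydro-1-benzofuran-2-yl]propan-1-ol
Product: 10 tert-butyl (2E)-3-{(2S)-2-[(2S)-1-hydroxypropan-2-yl]-2,3-dihydro-1-benzofuran-5-yl}prop-2-enoate, via 5-carbaldehyde 9 (not isolated)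
Conditions: MnO2 (activated, 10 equiv), Ph3P=CHCO2tBu (1.3 equiv), CH2Cl2, rt → 40 °C
Reagents that add atoms: tert-butyl (triphenyl-λ5-phosphanylidene)acetate, CC(C)(C)OC(=O)C=P(c1ccccc1)(c1ccccc1)c1ccccc1
Why: Tandem oxidation–Wittig olefination, in which MnO2 oxidises only the benzylic alcohol and the stabilised ylide traps aldehyde 9 as it forms to give the E-cinnamate, the saturated primary alcohol being inert to both reagents.

Step 8
Reactants: 10 tert-butyl (2E)-3-{(2S)-2-[(2S)-1-hydroxypropan-2-yl]-2,3-dihydro-1-benzofuran-5-yl}prop-2-enoate; 11 (2E)-3-(4-hydroxyphenyl)prop-2-enoic acid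
Product: 12 tert-butyl (2E)-3-[(2S)-2-{(2S)-1-[(2E)-3-(4-hydroxyphenyl)prop-2-enoyl]oxypropan-2-yl}-2,3-dihydro-1-benzofuran-5-yl]prop-2-enoate
Conditions: 11 (1.5 equiv), PPh3 (1.5 equiv), DIAD (1.5 equiv), THF, 0 °C → rt
Reagents that add atoms: none
Why: Mitsunobu esterification, in which the carboxylic acid of 11 is far more acidic than its phenol, so only the carboxylate displaces the alkoxyphosphonium ion of the primary alcohol, and since the reacting carbon is a CH2 group neither stereocentre is touched.

Step 9
Reactants: 12 tert-butyl (2E)-3-[(2S)-2-{(2S)-1-[(2E)-3-(4-hydroxyphenyl)prop-2-enoyl]oxypropan-2-yl}-2,3-dihydro-1-benzofuran-5-yl]prop-2-enoate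
Product: 13 (2E)-3-[(2S)-2-{(2S)-1-[(2E)-3-(4-hydroxyphenyl)prop-2-enoyl]oxypropan-2-yl}-2,3-dihydro-1-benzofuran-5-yl]prop-2-enoic acid (CNP0224846.1)
Conditions: TFA/CH2Cl2 (1:4), 0 °C → rt
Reagents that add atoms: none
Why: Acidolysis of a tert-butyl ester with loss of the tert-butyl cation as 2-methylpropene, conditions under which the primary-alkyl coumarate ester, the phenol, both E-alkenes and both stereocentres should be stable.

**Compound list**

1 | 2-ethenyl-2-methyloxirane (racemic) | CC1(C=C)CO1 | starting material
2 | 2-methylidenebut-3-en-1-ol | C=CC(=C)CO | intermediate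
3 | tert-butyl(dimethyl)[(2-methylidenebut-3-en-1-yl)oxy]silane | C=CC(=C)CO[Si](C)(C)C(C)(C)C | intermediate
4 | methyl 4-hydroxy-3-iodobenzoate | COC(=O)c1ccc(O)c(I)c1 | starting material
5 | methyl (2S)-2-{3-[tert-butyl(dimethyl)silyl]oxyprop-1-en-2-yl}-2,3-dihydro-1-benzofuran-5-carboxylate | C=C(CO[Si](C)(C)C(C)(C)C)[C@@H]1Cc2cc(C(=O)OC)ccc2O1 | intermediate
6 | methyl (2S)-2-(3-hydroxyprop-1-en-2-yl)-2,3-dihydro-1-benzofuran-5-carboxylate | C=C(CO)[C@@H]1Cc2cc(C(=O)OC)ccc2O1 | intermediate
7 | methyl (2S)-2-[(2S)-1-hydroxypropan-2-yl]-2,3-dihydro-1-benzofuran-5-carboxylate | C[C@@H](CO)[C@@H]1Cc2cc(C(=O)OC)ccc2O1 | intermediate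
8 | (2S)-2-[(2S)-5-(hydroxymethyl)-2,3-dihydro-1-benzofuran-2-yl]propan-1-ol | C[C@@H](CO)[C@@H]1Cc2cc(CO)ccc2O1 | intermediate
9 | (2S)-2-[(2S)-1-hydroxypropan-2-yl]-2,3-dihydro-1-benzofuran-5-carbaldehyde | C[C@@H](CO)[C@@H]1Cc2cc(C=O)ccc2O1 | intermediate
10 | tert-butyl (2E)-3-{(2S)-2-[(2S)-1-hydroxypropan-2-yl]-2,3-dihydro-1-benzofuran-5-yl}prop-2-enoate | C[C@@H](CO)[C@@H]1Cc2cc(/C=C/C(=O)OC(C)(C)C)ccc2O1 | intermediate
11 | (2E)-3-(4-hydroxyphenyl)prop-2-enoic acid | O=C(O)/C=C/c1ccc(O)cc1 | starting material
12 | tert-butyl (2E)-3-[(2S)-2-{(2S)-1-[(2E)-3-(4-hydroxyphenyl)prop-2-enoyl]oxypropan-2-yl}-2,3-dihydro-1-benzofuran-5-yl]prop-2-enoate | C[C@@H](COC(=O)/C=C/c1ccc(O)cc1)[C@@H]1Cc2cc(/C=C/C(=O)OC(C)(C)C)ccc2O1 | intermediate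
13 | (2E)-3-[(2S)-2-{(2S)-1-[(2E)-3-(4-hydroxyphenyl)prop-2-enoyl]oxypropan-2-yl}-2,3-dihydro-1-benzofuran-5-yl]prop-2-enoic acid | C[C@@H](COC(=O)/C=C/c1ccc(O)cc1)[C@@H]1Cc2cc(/C=C/C(=O)O)ccc2O1 | target

**Step count.** Total: 9 steps. Longest linear sequence: 9 steps (1 → 13); compounds 4 and 11 enter as purchased materials.

**Steps most likely to fail**

Step 3. The ligand may give insufficient control at C2, or the enantiomeric purity may erode because zerovalent palladium re-ionises the allylic aryl ether product; insertion into the wrong alkene would also lower the return. Fallback: setting out from 4 and 3, the annulation is run without a chiral ligand (Pd(OAc)2, NaHCO3, n-Bu4NCl, DMF, 80 °C) to give the racemic silyl ether F1. Its enantiomers are then separated by preparative chromatography on a chiral stationary phase (amylose carbamate column, supercritical CO2/MeOH), and the (2S)-enantiomer rejoins the route at 5. Asymmetric catalysis is thus replaced by resolution.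

Step 5. Facial selectivity may be poor if the C2 stereocentre opposes the catalyst, and alkene migration towards C2 would destroy that stereocentre. Fallback: setting out from 6, the directing group is changed from hydroxyl to carboxylate. The allylic alcohol is oxidised with MnO2 (CH2Cl2, rt) to the enal F2, and this is oxidised further with NaClO2/NaH2PO4/2-methyl-2-butene (t-BuOH/H2O, Pinnick oxidation) to the 2-substituted acrylic acid F3. F3 is hydrogenated with Ru(OAc)2[(R)-BINAP] (H2, MeOH), the substrate class on which this catalyst is most reliable, to give the saturated acid F4. The acid is then reduced with BH3·SMe2 (THF, 0 °C), which spares the methyl ester, and the sequence rejoins the route at 7.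

Step 8. Chemoselectivity may be incomplete, with alkylation of the phenol oxygen or oligomer formation, or the β-branched alcohol may convert slowly. Fallback: 11 is O-acetylated (Ac2O, aqueous NaOH, 0 °C) to (2E)-3-(4-acetoxyphenyl)prop-2-enoic acid F5. Setting out from 10, a Steglich esterification with F5 (EDC·HCl, DMAP, CH2Cl2, rt) gives the acetate-protected diester F6. The aryl acetate alone is then cleaved by aminolysis with pyrrolidine (CH2Cl2, 0 °C), and the sequence rejoins the route at 12.

**Further compounds**

F1 | step 3 | racemic methyl 2-{3-[tert-butyl(dimethyl)silyl]oxyprop-1-en-2-yl}-2,3-dihydro-1-benzofuran-5-carboxylate | C=C(CO[Si](C)(C)C(C)(C)C)C1Cc2cc(C(=O)OC)ccc2O1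
F2 | step 5 | methyl (2S)-2-(3-oxoprop-1-en-2-yl)-2,3-dihydro-1-benzofuran-5-carboxylate | C=C(C=O)[C@@H]1Cc2cc(C(=O)OC)ccc2O1
F3 | step 5 | 2-[(2S)-5-(methoxycarbonyl)-2,3-dihydro-1-benzofuran-2-yl]prop-2-enoic acid | C=C(C(=O)O)[C@@H]1Cc2cc(C(=O)OC)ccc2O1
F4 | step 5 | (2R)-2-[(2S)-5-(methoxycarbonyl)-2,3-dihydro-1-benzofuran-2-yl]propanoic acid | C[C@@H](C(=O)O)[C@@H]1Cc2cc(C(=O)OC)ccc2O1
F5 | step 8 | (2E)-3-(4-acetoxyphenyl)prop-2-enoic acid | CC(=O)Oc1ccc(/C=C/C(=O)O)cc1
F6 | step 8 | tert-butyl (2E)-3-[(2S)-2-{(2S)-1-[(2E)-3-(4-acetoxyphenyl)prop-2-enoyl]oxypropan-2-yl}-2,3-dihydro-1-benzofuran-5-yl]prop-2-enoate | C[C@@H](COC(=O)/C=C/c1ccc(OC(C)=O)cc1)[C@@H]1Cc2cc(/C=C/C(=O)OC(C)(C)C)ccc2O1
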